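**Plan**

1. Positions are numbered C-1 (methyl-bearing fusion carbon), C-2, C-3, C-4 (isopropyl carbinol), C-5 (fusion CH), C-6 (ester carbon), C-7=C-8(Me), C-9, C-10 (ring CH2CH2). The retrosynthesis cuts the C-6 ester C–O bond, then the C-4–isopropyl bond, then the C-1–methyl bond (back to a C-1=C-5 enone of a C-4 ketone), then the C-9–C-10 bond, then the cyclopropane bond C-5–C-7, the C-10–C-1 bond and the C-5–C-6 bond.
2. Enabling feature: in the seven-membered ring the C-9–C-10 ethano unit lies between the C-7=C-8 alkene and C-1, and the oxygenated sp3 C-6 separates C-7 from C-5. With C-1/C-5 written as an enone alkene, this is the C-8=C-7–C-6–C-5=C-1 diene of a cis-divinylcyclopropane rearrangement product, and C-9–C-10 is the σ bond that the [3,3] shift creates.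
3. Forward: the five-membered ring is bought as a ketal and acylated at C-5; C-10 (as CH2SiMe3) and an allylic chloride are installed; fluoride then builds the three-membered ring (C-5/C-6/C-7), which expands to the seven-membered ring in the same flask. Methyl, isopropyl and the ester follow.
4. Stereochemistry: C-6 comes from a CBS reduction and is the only centre carried through the key step, in which the cyclopropane diastereomers converge. C-1 is set by conjugate addition anti to the C-6 silyloxy group, C-5 by equilibration to the trans ring fusion, and C-4 by organocerium addition anti to the C-5–C-6 branch.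

Key step: step 8

Remark: compounds 1, 3 and 18 are taken as purchasable; the position numbers of the plan are used in the Why lines.

**Route**

Step 1
Reactants: 1 3-methylbut-2-enoyl chloride
Product: 2 N-methoxy-N,3-dimethylbut-2-enamide
Conditions: MeNH(OMe)·HCl, pyridine, CH2Cl2, 0 °C to rt
Reagents that add atoms: N,O-dimethylhydroxylamine hydrochloride (CNOC.Cl)
Why: Acylation of N,O-dimethylhydroxylamine by the acid chloride (Weinreb amide formation) is a standard amidation that leaves the conjugated alkene untouched.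

Step 2
Reactants: 3 6-bromo-1,4-dioxaspiro[4.4]non-6-ene; 2 N-methoxy-N,3-dimethylbut-2-enamide
Product: 5 1-(1,4-dioxaspiro[4.4]non-6-en-6-yl)-3-methylbut-2-en-1-one, via alkenyllithium 4 (not isolated)
Conditions: n-BuLi, THF, −78 °C; then 2, −78 to −20 °C; aqueous NH4Cl
Reagents that add atoms: none
Why: Bromine–lithium exchange on the ketal-masked 2-bromocyclopentenone gives 4, which should add only once to the Weinreb amide because the chelated tetrahedral intermediate survives until work-up, so the C-5–C-6 bond is formed at the ketone level.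

Step 3
Reactants: 5 1-(1,4-dioxaspiro[4.4]non-6-en-6-yl)-3-methylbut-2-en-1-one
Product: 6 (1S)-1-(1,4-dioxaspiro[4.4]non-6-en-6-yl)-3-methylbut-2-en-1-ol
Conditions: catecholborane, (R)-2-methyl-CBS-oxazaborolidine (20 mol %), toluene, −78 °C
Reagents that add atoms: none
Why: Corey–Bakshi–Shibata reduction, in which the α-branched ketal-bearing alkenyl group should act as the large substituent so that the (R)-catalyst gives the (S)-carbinol; this sets C-6, from which all other centres are derived, and catecholborane at low temperature should spare the alkenes.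

Step 4
Reactants: 6 (1S)-1-(1,4-dioxaspiro[4.4]non-6-en-6-yl)-3-methylbut-2-en-1-ol
Product: 7 {[(1S)-1-(1,4-dioxaspiro[4.4]non-6-en-6-yl)-3-methylbut-2-en-1-yl]oxy}tri(propan-2-yl)silane
Conditions: i-Pr3SiOTf, 2,6-lutidine, CH2Cl2, −78 to 0 °C
Reagents that add atoms: triisopropylsilyl trifluoromethanesulfonate (CC(C)[Si](C(C)C)(C(C)C)OS(=O)(=O)C(F)(F)F)
Why: Silylation with a silyl triflate and a hindered base protects the bis-allylic alcohol as a bulky, fluoride-tolerant ether without touching the ketal or C-6.

Step 5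
Reactants: 7 {[(1S)-1-(1,4-dioxaspiro[4.4]non-6-en-6-yl)-3-methylbut-2-en-1-yl]oxy}tri(propan-2-yl)silane
Product: 8 2-[(1S)-3-methyl-1-{[tri(propan-2-yl)silyl]oxy}but-2-en-1-yl]cyclopent-2-en-1-one
Conditions: pyridinium p-toluenesulfonate (10 mol %), acetone/H2O, rt
Reagents that add atoms: water (O)
Why: Mild acid-catalysed ketal hydrolysis unmasks the enone; the triisopropylsilyl ether should survive, and once the carbonyl is free C-6 is no longer prone to ionisation.

Step 6
Reactants: 8 2-[(1S)-3-methyl-1-{[tri(propan-2-yl)silyl]oxy}but-2-en-1-yl]cyclopent-2-en-1-one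
Product: 10 2-[(1S)-3-methyl-1-{[tri(propan-2-yl)silyl]oxy}but-2-en-1-yl]-3-[(trimethylsilyl)methyl]cyclopent-2-en-1-one, via selenide 9 (not isolated)
Conditions: Me3SiCH2MgCl, CuBr·SMe2 (10 mol %), THF, −78 °C; PhSeBr, −78 to 0 °C; then H2O2, pyridine, CH2Cl2, 0 °C to rt
Reagents that add atoms: (trimethylsilyl)methylmagnesium chloride (C[Si](C)(C)C[Mg]Cl)
Why: Copper-catalysed conjugate addition of the silylmethyl Grignard reagent, selenenylation of the enolate anti to the new substituent and selenoxide syn-elimination (which runs toward C-1, away from the oxygen-bearing C-6) should restore the enone with C-10 in place as CH2SiMe3, a masked exocyclic dienolate.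

Step 7
Reactants: 10 2-[(1S)-3-methyl-1-{[tri(propan-2-yl)silyl]oxy}but-2-en-1-yl]-3-[(trimethylsilyl)methyl]cyclopent-2-en-1-one
Product: 11 2-[(1R)-2-chloro-3-methyl-1-{[tri(propan-2-yl)silyl]oxy}but-3-en-1-yl]-3-[(trimethylsilyl)methyl]cyclopent-2-en-1-one (both epimers at the chlorine-bearing carbon; the descriptor changes only because chlorine alters the priorities)
Conditions: Ca(OCl)2, solid CO2, CH2Cl2/H2O, 0 °C
Reagents that add atoms: calcium hypochlorite ([Ca+2].[O-]Cl.[O-]Cl)
Why: Ene-type allylic chlorination by hypochlorous acid should attack only the electron-rich trisubstituted alkene, placing chlorine on C-7 and turning the dimethylvinyl end into the isopropenyl group; the configuration at C-7 does not matter because it is erased in step 8.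

Step 8
Reactants: 11 2-[(1R)-2-chloro-3-methyl-1-{[tri(propan-2-yl)silyl]oxy}but-3-en-1-yl]-3-[(trimethylsilyl)methyl]cyclopent-2-en-1-one
Product: 13 (8S)-6-methyl-8-{[tri(propan-2-yl)silyl]oxy}-3,4,5,8-tetrahydroazulen-1(2H)-one, via spiro-divinylcyclopropane 12 (not isolated)
Conditions: CsF, 18-crown-6 (cat.), anhydrous MeCN, 0 °C to rt; then toluene, 100 °C
Reagents that add atoms: none
Why: Fluoride removes the silyl group from C-10 and so generates the exocyclic dienolate regiospecifically; its α-carbon C-5 displaces chloride at C-7 (3-exo-tet enolate alkylation, as in the classical closure of γ-halo ketones to cyclopropyl ketones) to give the spiro-divinylcyclopropanes 12 as a cis/trans mixture. The cis isomers then undergo the divinylcyclopropane–cycloheptadiene (Cope) rearrangement, a concerted [3,3] shift through a boat transition state in which the strained C-5–C-7 bond breaks while the methylene termini C-9 and C-10 join, so the three-membered ring expands to the seven-membered ring with the C-7=C-8 alkene and the C-1=C-5 enone in place; the closest precedent is the rearrangement of cis-divinylcyclopropanes released by unmasking the second vinyl group. The trans isomers should be funnelled in as well, because the C-5–C-7 bond is doubly allylic and α to the ketone and reopens reversibly at 100 °C (one-centre epimerisation, besides a reversible retro-Claisen shift to a dihydrooxepine), so every diastereomer of 12 should end as 13. No stereocenter is created: C-6 keeps all four bonds, its configuration from step 3 becomes the only stereocenter of 13, and the two uncontrolled cyclopropane centres C-5 and C-7 become trigonal. The selectivity needed is carbon alkylation at C-5 rather than at C-10 (five-membered ring) or at oxygen, without β-elimination of the C-6 silyloxy group; it rests on the α-preference of dienolates (as in the alkylation of Hagemann's ester), the kinetic advantage of three-membered ring closure and the poor leaving ability of the triisopropylsilyloxide.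

Step 9
Reactants: 13 (8S)-6-methyl-8-{[tri(propan-2-yl)silyl]oxy}-3,4,5,8-tetrahydroazulen-1(2H)-one
Product: 15 (3aS,8S,8aS)-3a,6-dimethyl-8-{[tri(propan-2-yl)silyl]oxy}-3,3a,4,5,8,8a-hexahydroazulen-1(2H)-one, via silyl enol ether 14 (not isolated)
Conditions: MeMgBr, CuBr·SMe2 (10 mol %), Me3SiCl, HMPA, THF, −78 to −40 °C; then K2CO3, MeOH, 0 °C to rt
Reagents that add atoms: methylmagnesium bromide (C[Mg]Br)
Why: Chlorotrimethylsilane-accelerated copper-catalysed 1,4-addition should deliver methyl to C-1 on the face opposite the bulky C-6 silyloxy group, trapping as 14 prevents β-elimination of that group, and methanolysis with base equilibration at the enolisable C-5 should settle on the trans-fused ketone, in which the C-4 carbonyl and the C-6 silyloxy group are anti and both pseudo-equatorial.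

Step 10
Reactants: 15 (3aS,8S,8aS)-3a,6-dimethyl-8-{[tri(propan-2-yl)silyl]oxy}-3,3a,4,5,8,8a-hexahydroazulen-1(2H)-one
Product: 16 (3R,3aS,4S,8aS)-6,8a-dimethyl-3-(propan-2-yl)-4-{[tri(propan-2-yl)silyl]oxy}-1,2,3,3a,4,7,8,8a-octahydroazulen-3-ol
Conditions: i-PrMgCl, CeCl3 (anhydrous), THF, −78 to 0 °C; aqueous NH4Cl
Reagents that add atoms: isopropylmagnesium chloride (CC(C)[Mg]Cl)
Why: Organocerium 1,2-addition (little enolisation or reduction) should occur on the cyclopentanone face opposite the adjacent C-5–C-6 branch, from the side of H-5, which places the new hydroxyl cis to the angular methyl and sets C-4.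

Step 11
Reactants: 16 (3R,3aS,4S,8aS)-6,8a-dimethyl-3-(propan-2-yl)-4-{[tri(propan-2-yl)silyl]oxy}-1,2,3,3a,4,7,8,8a-octahydroazulen-3-ol
Product: 17 (3R,3aS,4S,8aS)-6,8a-dimethyl-3-(propan-2-yl)-1,2,3,3a,4,7,8,8a-octahydroazulene-3,4-diol
Conditions: Bu4NF, THF, rt to 40 °C
Reagents that add atoms: none
Why: Fluoride cleaves the Si–O bond of the hindered silyl ether without affecting the tertiary alcohol, the alkene or any stereocenter.

Step 12
Reactants: 17 (3R,3aS,4S,8aS)-6,8a-dimethyl-3-(propan-2-yl)-1,2,3,3a,4,7,8,8a-octahydroazulene-3,4-diol; 18 4-(acetyloxy)benzoyl chloride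
Product: 19 (3R,3aS,4S,8aS)-3-hydroxy-6,8a-dimethyl-3-(propan-2-yl)-1,2,3,3a,4,7,8,8a-octahydroazulen-4-yl 4-(acetyloxy)benzoate
Conditions: Et3N, 4-(dimethylamino)pyridine (cat.), CH2Cl2, 0 °C to rt
Reagents that add atoms: none
Why: Nucleophile-catalysed acylation should be selective for the secondary allylic hydroxyl over the hindered tertiary one and retains C-6 because the C–O bond is not broken.

Step 13
Reactants: 19 (3R,3aS,4S,8aS)-3-hydroxy-6,8a-dimethyl-3-(propan-2-yl)-1,2,3,3a,4,7,8,8a-octahydroazulen-4-yl 4-(acetyloxy)benzoate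
Product: 20 (3R,3aS,4S,8aS)-3-hydroxy-6,8a-dimethyl-3-(propan-2-yl)-1,2,3,3a,4,7,8,8a-octahydroazulen-4-yl 4-hydroxybenzoate
Conditions: K2CO3 (cat.), MeOH, 0 °C
Reagents that add atoms: none
Why: Base-catalysed methanolysis should remove the phenolic acetate (phenoxide leaving group) much faster than it attacks the hindered, electron-rich benzoate of the secondary alcohol, releasing the target.

**Compound list**

1 | 3-methylbut-2-enoyl chloride | CC(C)=CC(Cl)=O | starting material
2 | N-methoxy-N,3-dimethylbut-2-enamide | CC(C)=CC(=O)N(C)OC | intermediate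
3 | 6-bromo-1,4-dioxaspiro[4.4]non-6-ene | BrC1=CCCC12OCCO2 | starting material
4 | (1,4-dioxaspiro[4.4]non-6-en-6-yl)lithium, formed in the flask | [Li]C1=CCCC12OCCO2 | intermediate
5 | 1-(1,4-dioxaspiro[4.4]non-6-en-6-yl)-3-methylbut-2-en-1-one | CC(C)=CC(=O)C1=CCCC12OCCO2 | intermediate
6 | (1S)-1-(1,4-dioxaspiro[4.4]non-6-en-6-yl)-3-methylbut-2-en-1-ol | CC(C)=C[C@H](O)C1=CCCC12OCCO2 | intermediate
7 | {[(1S)-1-(1,4-dioxaspiro[4.4]non-6-en-6-yl)-3-methylbut-2-en-1-yl]oxy}tri(propan-2-yl)silane | CC(C)=C[C@H](O[Si](C(C)C)(C(C)C)C(C)C)C1=CCCC12OCCO2 | intermediate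
8 | 2-[(1S)-3-methyl-1-{[tri(propan-2-yl)silyl]oxy}but-2-en-1-yl]cyclopent-2-en-1-one | CC(C)=C[C@H](O[Si](C(C)C)(C(C)C)C(C)C)C1=CCCC1=O | intermediate
9 | 2-[(1S)-3-methyl-1-{[tri(propan-2-yl)silyl]oxy}but-2-en-1-yl]-2-(phenylselanyl)-3-[(trimethylsilyl)methyl]cyclopentan-1-one, ring-carbon epimers, formed in the flask | CC(C)=C[C@H](O[Si](C(C)C)(C(C)C)C(C)C)C1([Se]c2ccccc2)C(C[Si](C)(C)C)CCC1=O | intermediate
10 | 2-[(1S)-3-methyl-1-{[tri(propan-2-yl)silyl]oxy}but-2-en-1-yl]-3-[(trimethylsilyl)methyl]cyclopent-2-en-1-one | CC(C)=C[C@H](O[Si](C(C)C)(C(C)C)C(C)C)C1=C(C[Si](C)(C)C)CCC1=O | intermediate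
11 | 2-[(1R)-2-chloro-3-methyl-1-{[tri(propan-2-yl)silyl]oxy}but-3-en-1-yl]-3-[(trimethylsilyl)methyl]cyclopent-2-en-1-one, both epimers at the chlorine-bearing carbon | C=C(C)C(Cl)[C@H](O[Si](C(C)C)(C(C)C)C(C)C)C1=C(C[Si](C)(C)C)CCC1=O | intermediate
12 | (1S)-7-methylidene-2-(prop-1-en-2-yl)-1-{[tri(propan-2-yl)silyl]oxy}spiro[2.4]heptan-4-one, diastereomer mixture at C-2 and C-3, formed in the flask | C=C(C)C1[C@H](O[Si](C(C)C)(C(C)C)C(C)C)C12C(=C)CCC2=O | intermediate
13 | (8S)-6-methyl-8-{[tri(propan-2-yl)silyl]oxy}-3,4,5,8-tetrahydroazulen-1(2H)-one | CC1=C[C@H](O[Si](C(C)C)(C(C)C)C(C)C)C2=C(CC1)CCC2=O | intermediate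
14 | {[(3aS,8S)-3a,6-dimethyl-8-{[tri(propan-2-yl)silyl]oxy}-2,3,3a,4,5,8-hexahydroazulen-1-yl]oxy}trimethylsilane, formed in the flask | CC1=C[C@H](O[Si](C(C)C)(C(C)C)C(C)C)C2=C(O[Si](C)(C)C)CC[C@]2(C)CC1 | intermediate
15 | (3aS,8S,8aS)-3a,6-dimethyl-8-{[tri(propan-2-yl)silyl]oxy}-3,3a,4,5,8,8a-hexahydroazulen-1(2H)-one | CC1=C[C@H](O[Si](C(C)C)(C(C)C)C(C)C)[C@@H]2[C@@](C)(CC1)CCC2=O | intermediate
16 | (3R,3aS,4S,8aS)-6,8a-dimethyl-3-(propan-2-yl)-4-{[tri(propan-2-yl)silyl]oxy}-1,2,3,3a,4,7,8,8a-octahydroazulen-3-ol | CC1=C[C@H](O[Si](C(C)C)(C(C)C)C(C)C)[C@@H]2[C@@](C)(CC1)CC[C@@]2(O)C(C)C | intermediate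
17 | (3R,3aS,4S,8aS)-6,8a-dimethyl-3-(propan-2-yl)-1,2,3,3a,4,7,8,8a-octahydroazulene-3,4-diol | CC1=C[C@H](O)[C@@H]2[C@@](C)(CC1)CC[C@@]2(O)C(C)C | intermediate
18 | 4-(acetyloxy)benzoyl chloride | CC(=O)Oc1ccc(cc1)C(Cl)=O | starting material
19 | (3R,3aS,4S,8aS)-3-hydroxy-6,8a-dimethyl-3-(propan-2-yl)-1,2,3,3a,4,7,8,8a-octahydroazulen-4-yl 4-(acetyloxy)benzoate | CC1=C[C@H](OC(=O)c2ccc(OC(C)=O)cc2)[C@@H]2[C@@](C)(CC1)CC[C@@]2(O)C(C)C | intermediate
20 | (3R,3aS,4S,8aS)-3-hydroxy-6,8a-dimethyl-3-(propan-2-yl)-1,2,3,3a,4,7,8,8a-octahydroazulen-4-yl 4-hydroxybenzoate | CC1=C[C@H](OC(=O)c2ccc(O)cc2)[C@@H]2[C@@](C)(CC1)CC[C@@]2(O)C(C)C | target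

**Step count and risks**

Total: 13 steps. Longest linear sequence: 13 steps (1 to 20).

Steps most likely to fail:

Step 8. The fluoride-generated dienolate may close through C-10 to a five-membered ring or through oxygen, may expel the C-6 silyloxy group by β-elimination, or the trans-cyclopropanes may fail to epimerise before decomposition. The fallback replaces the irreversible chloride displacement by a reversible zerovalent palladium π-allyl manifold (Tsuji–Trost) and sets out from 10. Allylic oxidation of the (E)-methyl group with SeO2 (cat.) and t-BuOOH in CH2Cl2 should give 2-[(1S,2E)-4-hydroxy-3-methyl-1-{[tri(propan-2-yl)silyl]oxy}but-2-en-1-yl]-3-[(trimethylsilyl)methyl]cyclopent-2-en-1-one F1. Methyl chloroformate and pyridine should convert it into methyl (2E,4S)-2-methyl-4-{5-oxo-2-[(trimethylsilyl)methyl]cyclopent-1-en-1-yl}-4-{[tri(propan-2-yl)silyl]oxy}but-2-en-1-yl carbonate F2. Pd(PPh3)4 in THF at 60 °C should ionise the carbonate; the methoxide released on loss of carbon dioxide removes the silyl group from C-10, and the dienolate/π-allyl pair closes reversibly at C-5/C-7 to 12. The cyclopropane is drained by the same Cope rearrangement, so the fallback comes back at 13.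

Step 9. The methyl group may add sluggishly to the fully substituted β-carbon, the enolate may lose the silyloxy group, or protonation may leave the cis ring fusion. The fallback sets out from 13. Corey–Chaykovsky cyclopropanation with dimethylsulfoxonium methylide (Me3S(O)I, NaH, DMSO) on the face anti to the silyloxy group should give the 3a,8a-methano-bridged ketone (8S)-6-methyl-8-{[tri(propan-2-yl)silyl]oxy}-3,3a,4,5,8,8a-hexahydro-3a,8a-methanoazulen-1(2H)-one F3. SmI2 with HMPA and t-BuOH in THF should then cleave the cyclopropane bond between C-8a and the bridging carbon (the bond aligned with the ketyl), which turns the bridge into the angular methyl; the resulting enolate is protonated in the flask at low temperature. The same base equilibration then returns the route at 15. This addresses the addition and the elimination; the ring-fusion outcome still rests on the equilibration.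

Step 3. The two alkenyl groups on the carbonyl may be too alike for high enantioselectivity. The fallback sets out from 5. Luche reduction (NaBH4, CeCl3·7H2O, MeOH, −40 °C) should give racemic 1-(1,4-dioxaspiro[4.4]non-6-en-6-yl)-3-methylbut-2-en-1-ol F4. Lipase-catalysed kinetic resolution (Burkholderia cepacia lipase, vinyl acetate, t-BuOMe, rt) should acetylate the (R)-enantiomer to (1R)-1-(1,4-dioxaspiro[4.4]non-6-en-6-yl)-3-methylbut-2-en-1-yl acetate F5 and leave the (S)-alcohol, which is 6.

**Further compounds**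

F1 | step 8 | 2-[(1S,2E)-4-hydroxy-3-methyl-1-{[tri(propan-2-yl)silyl]oxy}but-2-en-1-yl]-3-[(trimethylsilyl)methyl]cyclopent-2-en-1-one | OC/C(C)=C/[C@H](O[Si](C(C)C)(C(C)C)C(C)C)C1=C(C[Si](C)(C)C)CCC1=O
F2 | step 8 | methyl (2E,4S)-2-methyl-4-{5-oxo-2-[(trimethylsilyl)methyl]cyclopent-1-en-1-yl}-4-{[tri(propan-2-yl)silyl]oxy}but-2-en-1-yl carbonate | COC(=O)OC/C(C)=C/[C@H](O[Si](C(C)C)(C(C)C)C(C)C)C1=C(C[Si](C)(C)C)CCC1=O
F3 | step 9 | (8S)-6-methyl-8-{[tri(propan-2-yl)silyl]oxy}-3,3a,4,5,8,8a-hexahydro-3a,8a-methanoazulen-1(2H)-one, methylene bridge anti to the silyloxy group | CC1=C[C@H](O[Si](C(C)C)(C(C)C)C(C)C)[C@]23C[C@]3(CC1)CCC2=O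
F4 | step 3 | racemic 1-(1,4-dioxaspiro[4.4]non-6-en-6-yl)-3-methylbut-2-en-1-ol | CC(C)=CC(O)C1=CCCC12OCCO2
F5 | step 3 | (1R)-1-(1,4-dioxaspiro[4.4]non-6-en-6-yl)-3-methylbut-2-en-1-yl acetate | CC(C)=C[C@@H](OC(C)=O)C1=CCCC12OCCO2
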